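## Structural features

The target is a longipin-2-en-1-one. Its core is a cyclobutane (C4, C5, C11, C10) whose two diagonals are bridged on opposite faces: C4/C11 by the enone C3(Me)=C2–C1(=O), and C5/C10 by C6(Me2)–C7–C8–C9. The atom numbers of the target are used for every intermediate. Four of the six stereocentres (C4, C5, C11 and the quaternary C10) are contiguous on the four-membered ring and are locked to one another by the bridging. The other two are the carbinol carbons C7 and C9, trans to each other, each next to a quaternary carbon (C6, C10), and each carrying a different ester (isovalerate on C7, tiglate on C9). Fragile points are the β,β-disubstituted enone (reducible, γ-acidic), the tiglate (a Michael acceptor of fixed E geometry), the two secondary esters of a 1,3-diol (acyl migration, β-elimination at the keto stage) and the strained cyclobutane. The difficulty is twofold. First, the doubly bridged cyclobutane with a quaternary carbon must be built. Second, the C6–C9 bridge lies over a core whose C4 and C11 sides differ only through the distant enone, so C7 and C9 cannot be relayed from the core; they need one reagent-controlled step, a 1,3-relay, and a way to tell the two oxygens apart. The key step exploits C10: it is the only cyclobutane carbon with a methyl and no hydrogen, hence the only one that can be a tertiary cation, and it is flanked by the carbinyl position C4. The C4–C5 bond can therefore form when the external bond C5–C10 of a cyclopropane (C5, C10, C11) fused to the cyclohexenone shifts onto a C4 cation; the C1 carbonyl keeps the six-membered ring flat and makes charge on C11 or C2 unfavourable.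

## Logic of the disconnections

**34 ⇒ 32 + 33.** Cut: the C7–O acyl bond. The isovalerate goes on last because the step before leaves exactly this hydroxyl free. Gain: one ester fewer, no new stereocentre. Demand: acylation of a neopentyl secondary alcohol without moving the C9 ester.

**32 ⇒ 30 + 31.** Cut: the C9 O–acyl bond and the C7–H bond together (Tishchenko-type hydride transfer). One operation reduces C7 from the C9 oxygen (1,3-anti), acylates only O9 and leaves the C1 enone alone. Gain: the C7 configuration and the oxygen differentiation collapse into one stereocentre, C9, in a β-hydroxy ketone. Demand: hemiacetal formation and hydride transfer with a conjugated aldehyde, faster than retro-aldol or acyl migration.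

**30 ⇒ 28 (through 29), and 28 ⇒ 27.** Cut: the C9–O bond, then the C8=C9 unsaturation. The two faces of C9 are distinguished only by the far enone, so C9 is set by a chiral catalyst on a prochiral enone β-carbon. Gain: a seven-membered ketone without carbinol stereocentres. Demand: the C8=C9 enone must react before the C2=C3 enone; dehydrogenation can go only to C8 because C6 is quaternary.

**27 ⇒ 26.** Cut: C9–C10 (with the C–H of the C10 methyl). A tertiary radical at C10 is available from the exocyclic methylene, and the chain on C5 is held cis-1,3 to it across the cyclobutane. Gain: the seven-membered ring and the C10 stereocentre disappear. Demand: 7-endo addition to the enone must outrun reduction of the radical.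

**26 ⇒ 23 + 24 (through 25), 23 ⇒ 22 ⇒ 21.** Cut: C7–C8, plus oxidation-level changes at C7. The vinyl ketone is made last because it is the most sensitive function. Gain: C7 is carried as a benzoyloxymethyl group. Demand: vinyl addition to the aldehyde in the presence of the hindered C1 ketone.

**21 ⇒ 19 (through 20).** Cut: C4–C5; reconnect C5–C10; put oxygen on C4; methylene back to methyl. Gain: the cyclobutane becomes a cyclopropane fused to a cyclohexenone, which carbene chemistry can reach. Demand: an exo chain on C5, a leaving group on C4 anti to C5, and a C7 group that cannot trap the C10 cation. An ester carbonyl on C6 would sit 1,3 to C10 across the cyclobutane and could close a δ-lactone, so C7 is kept as CH2OBz.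

**19 ⇒ 18 ⇒ 16 (through 17).** Cut: the silyl group, then the C2=C3 unsaturation. The C4 oxygen must already be present when the enone is made: a C1 dienolate extending to C4 would be a norcaradiene enolate that can open to a cycloheptatriene and scramble C5, C10 and C11. Gain: a saturated ketone with an auxiliary C3 stereocentre that is erased afterwards. Demand: enolisation only towards C2.

**16 ⇒ 15.** Cut: C11–C10 and C11–C5. The intramolecular carbene addition closes the six-membered ring and the cyclopropane together and transfers the alkene geometry to the exo chain. Gain: an acyclic diazoketone. Demand: an (E)-trisubstituted alkene and carbene attack anti to the allylic silyloxy group.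

**15 ⇒ 12 + 13 (through 14), 12 ⇒ 11 ⇒ 9 (through 10), 9 ⇒ 8.** Cut: C1–C11; then the C1 oxidation level is traced back to a vinyl group and the silyl ether to the alcohol. Demand: mild acyl activation and hydroboration of only the terminal alkene.

**8 ⇒ 5 + 6 (through 7).** Cut: C3–C4. The absolute configuration of the whole synthesis enters here (C4, with C3 as helper). Demand: a closed transition state with catalyst-controlled face selection on an α-branched enal.

**5 ⇒ 3 + 4, 3 ⇒ 2 ⇒ 1.** Cut: the C5=C10 alkene. A stabilised ylide gives the (E)-enal; the aldehyde partner comes from a symmetric diol. Demand: E selectivity at a neopentyl aldehyde.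

## Other disconnections considered

**Alternative 1:** Cut C5–C6 and C8–C9. The C6–C7–C8 unit is an oxyallyl cation from the bromo ketone A3, and C5=C4–C10=C9 is the silyloxydiene A2. The forward (4+3) cycloaddition would give the bicyclo[5.4.0]undecenone A1. Locant note: the dioxolane carbon of A1 is C1 of the target numbering (flanked by C2 and C11); calling it C3 would be a misnumbering.
- In favour: two ring bonds and the gem-dimethyl ketone arise in one convergent step from simple pieces. C7 (ketone) and C9 (silyl ether) come out differentiated; on this point it is better than the chosen plan, which needs a separate Tishchenko step. A1 would be reached in fewer steps than 27; here it is also better.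
- Against: the hindered CMe2 terminus must bond to the ring carbon C5. The C5/C9 relationship depends on a compact versus extended transition state and on the enol ether geometry. The adduct is racemic without an added control element. Most important, the cyclobutane is still missing: C10–C11 must be closed onto the tetrasubstituted C4=C10 alkene by a 4-exo enol/cation or radical step, and the C3 methyl and the C2=C3 unsaturation are still to come.
- Comparison: structurally it makes the easy ring first and leaves the strained ring for a late closure of uncertain feasibility; the chosen plan makes the cyclobutane from a cyclopropane and closes the seven-membered ring afterwards. Mechanistically the cycloaddition is as well established a reaction class as the ring expansion (equal). Step economy is better up to A1 and worse, and less certain, after it.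

**Alternative 2:** Cut C4–C10. A Lewis acid opens the cis-fused 9,10-epoxide A5 at the tertiary carbon; C4 of the C3=C4 alkene traps the C10 cation; loss of a C2 proton gives A4.
- In favour: it follows the likely biogenesis. The C9 oxygen keeps its configuration from the epoxide and C10 is formed with inversion, so C9, C10 and the pre-installed C7 ester are defined before the closure; this is better than the chosen plan, where C9 needs its own catalyst-controlled step. After the key step only allylic oxidation at C1 and one acylation remain, a shorter ending than in the chosen plan.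
- Against: a four-membered ring must be formed by 4-exo attack of an alkene on a cation in a mobile seven-membered ring. It competes with hydride shift to a C9 ketone, proton loss to allylic alcohols and transannular paths. A5 needs a stereodefined himachalene and a face-selective epoxidation of a flexible ring. The last allylic oxidation must spare two esters and the C3 methyl.
- Comparison: both plans are cationic and make one skeletal bond in the key step (equal), and both are roughly strain-neutral on paper (epoxide for cyclobutane there, cyclopropane for cyclobutane here). In the chosen plan the migrating bond is held in place by a rigid bicycle; Alternative 2 pays an entropic and alignment cost. It is stronger in late-stage brevity and C9 control, weaker in predictability of the key event.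

**Alternative 3:** Cut C2=C3. A chiral primary amine salt would convert one of the two enantiotopic acetyl groups of the meso diketone A7 into an enamine, which adds to the other acetyl and dehydrates to the enone A6.
- In favour: one catalytic step would set the absolute configuration of all four cyclobutane stereocentres from an achiral compound and form the enone directly. This is better than the chosen plan, which spends separate steps on a helper stereocentre, dehydrogenation and desilylation. The vinylogous ester tells the C7 and C9 oxygens apart, equal to what the chosen plan reaches.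
- Against: the difficulty moves into A7, a tetrasubstituted cyclobutane with cis-1,3 acetyl groups and the seven-membered bridge on the other face, for which no short access is evident. The condensation must build a bridged enone on a cyclobutane, and the catalyst must distinguish acetyl groups that differ only by a remote mirror plane. The C7/C9 configurations are as remote from the enone as in the chosen plan (equal problem), and 1,2-reduction of a vinylogous ester followed by hydrolysis tends to eliminate.
- Comparison: more elegant and shorter at the core stage if A7 were available; the chosen plan builds its key-step substrate by known, stereochemically accountable steps.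

Key step: step 12

Assumption: (S)-TRIP in step 4 and the (R,S) antipode of Josiphos in step 19 are taken to give the facial sense drawn (by analogy with the parent reactions); if either is reversed on these substrates the mirror-image ligand is used and nothing else changes.

## Route

Step 1
Reactants: 1 2,2-dimethylpropane-1,3-diol
Product: 2 3-hydroxy-2,2-dimethylpropyl benzoate
Conditions: BzCl (0.9 equiv), pyridine, CH2Cl2, 0 °C to rt, diol in excess
Reagents that add atoms: benzoyl chloride, O=C(Cl)c1ccccc1
Why: Mono-acylation of a symmetric primary diol; the excess diol is removed by aqueous extraction. No stereocentre is involved.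

Step 2
Reactants: 2 3-hydroxy-2,2-dimethylpropyl benzoate
Product: 3 2,2-dimethyl-3-oxopropyl benzoate
Conditions: TEMPO (10 mol%), PhI(OAc)2 (1.1 equiv), CH2Cl2, rt
Reagents that add atoms: none
Why: Oxoammonium (TEMPO) oxidation of a primary alcohol stops at the aldehyde, which has no α-hydrogen and cannot enolise.

Step 3
Reactants: 3 2,2-dimethyl-3-oxopropyl benzoate; 4 2-(triphenylphosphoranylidene)propanal
Product: 5 (3E)-2,2,4-trimethyl-5-oxopent-3-en-1-yl benzoate
Conditions: toluene, 100 °C
Reagents that add atoms: none
Why: Wittig reaction of a stabilised formyl ylide gives the (E)-trisubstituted enal, with the formyl group trans to the quaternary carbon; this geometry later becomes the exo position of the chain on C5.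

Step 4
Reactants: 5 (3E)-2,2,4-trimethyl-5-oxopent-3-en-1-yl benzoate; 6 (Z)-crotylboronic acid pinacol ester
Product: 8 (3E,5S,6R)-5-hydroxy-2,2,4,6-tetramethylocta-3,7-dien-1-yl benzoate, via pinacol borate ester 7 (not isolated)
Conditions: (S)-TRIP [(S)-3,3'-bis(2,4,6-triisopropylphenyl)-1,1'-binaphthyl-2,2'-diyl hydrogen phosphate] (5 mol%), 4 Å MS, toluene, −30 °C; aq. NaHCO3
Reagents that add atoms: none
Why: Chiral phosphoric acid-catalysed crotylboration through a closed chair transition state: the (Z)-crotyl group gives the syn adduct (sets C3 relative to C4) and the catalyst directs addition to the Si face of the aldehyde (sets C4, S). Only 1,2-addition occurs.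

Step 5
Reactants: 8 (3E,5S,6R)-5-hydroxy-2,2,4,6-tetramethylocta-3,7-dien-1-yl benzoate
Product: 9 (3E,5S,6R)-5-[(tert-butyldimethylsilyl)oxy]-2,2,4,6-tetramethylocta-3,7-dien-1-yl benzoate
Conditions: TBSOTf, 2,6-lutidine, CH2Cl2, −78 to 0 °C
Reagents that add atoms: tert-butyldimethylsilyl trifluoromethanesulfonate, CC(C)(C)[Si](C)(C)OS(=O)(=O)C(F)(F)F
Why: Silylation of a hindered allylic alcohol with the silyl triflate; the bulky, weakly basic silyl ether later steers the carbene and does not form oxonium ylides.

Step 6
Reactants: 9 (3E,5S,6R)-5-[(tert-butyldimethylsilyl)oxy]-2,2,4,6-tetramethylocta-3,7-dien-1-yl benzoate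
Product: 11 (3E,5S,6R)-5-[(tert-butyldimethylsilyl)oxy]-8-hydroxy-2,2,4,6-tetramethyloct-3-en-1-yl benzoate, via alkyl-9-BBN adduct 10 (not isolated)
Conditions: 9-BBN (1.2 equiv), THF, 0 °C to rt; NaBO3·4H2O, THF/H2O, rt
Reagents that add atoms: 9-borabicyclo[3.3.1]nonane, C1CCC2CCCC1B2 (boron of 10 only); sodium perborate, [Na+].[O-]OB=O (hydroxyl oxygen of 11)
Why: Anti-Markovnikov hydroboration–oxidation; 9-BBN reacts with the monosubstituted vinyl group and not with the trisubstituted alkene, and perborate oxidises the C–B bond without cleaving the benzoate.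

Step 7
Reactants: 11 (3E,5S,6R)-5-[(tert-butyldimethylsilyl)oxy]-8-hydroxy-2,2,4,6-tetramethyloct-3-en-1-yl benzoate
Product: 12 (3R,4S,5E)-8-(benzoyloxy)-4-[(tert-butyldimethylsilyl)oxy]-3,5,7,7-tetramethyloct-5-enoic acid
Conditions: TEMPO (20 mol%), PhI(OAc)2 (2.5 equiv), MeCN/H2O (1:1), rt
Reagents that add atoms: water, O
Why: TEMPO/iodine(III) oxidation takes the primary alcohol through the aldehyde hydrate to the acid under near-neutral conditions that spare the silyl ether, benzoate and alkene; the γ-oxygen stays silylated, so no lactone forms.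

Step 8
Reactants: 12 (3R,4S,5E)-8-(benzoyloxy)-4-[(tert-butyldimethylsilyl)oxy]-3,5,7,7-tetramethyloct-5-enoic acid; 13 (trimethylsilyl)diazomethane
Product: 15 (3E,5S,6R)-5-[(tert-butyldimethylsilyl)oxy]-9-diazo-2,2,4,6-tetramethyl-8-oxonon-3-en-1-yl benzoate, via mixed carbonic anhydride 14 (not isolated)
Conditions: ClCO2Et, Et3N, THF, −15 °C; TMSCHN2 (2 equiv), MeCN, 0 °C to rt
Reagents that add atoms: ethyl chloroformate, CCOC(Cl)=O (atoms of 14 only)
Why: Acylation of the diazo carbon by a mixed anhydride (Arndt–Eistert-type diazoketone synthesis) avoids an acid chloride and HCl; the carbonate leaving group removes the silyl group to give the diazomethyl ketone (C11 attached to C1).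

Step 9
Reactants: 15 (3E,5S,6R)-5-[(tert-butyldimethylsilyl)oxy]-9-diazo-2,2,4,6-tetramethyl-8-oxonon-3-en-1-yl benzoate
Product: 16 2-[(1R,4R,5S,6S,7S)-5-[(tert-butyldimethylsilyl)oxy]-4,6-dimethyl-2-oxobicyclo[4.1.0]heptan-7-yl]-2-methylpropyl benzoate
Conditions: Cu(acac)2 (5 mol%), toluene, 80 °C, slow addition of 15 (final 0.01 M)
Reagents that add atoms: none
Why: Intramolecular copper-carbene cyclopropanation of a 1-diazohept-6-en-2-one; the concerted syn addition puts the chain exo on C5 and makes the ring fusion cis. In the chair-like transition state the C3 methyl and C4 silyloxy groups are both pseudo-equatorial and the allylic C–H eclipses the alkene, so the carbene enters anti to the silyl ether; this sets C5, C10 and C11 relative to C4.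

Step 10
Reactants: 16 2-[(1R,4R,5S,6S,7S)-5-[(tert-butyldimethylsilyl)oxy]-4,6-dimethyl-2-oxobicyclo[4.1.0]heptan-7-yl]-2-methylpropyl benzoate
Product: 18 2-[(1R,5S,6S,7S)-5-[(tert-butyldimethylsilyl)oxy]-4,6-dimethyl-2-oxobicyclo[4.1.0]hept-3-en-7-yl]-2-methylpropyl benzoate, via trimethylsilyl enol ether 17 (not isolated)
Conditions: TMSOTf, Et3N, CH2Cl2, 0 °C; Pd(OAc)2 (1.1 equiv), MeCN, rt
Reagents that add atoms: trimethylsilyl trifluoromethanesulfonate, C[Si](C)(C)OS(=O)(=O)C(F)(F)F (atoms of 17 only)
Why: Saegusa–Ito dehydrogenation: the ketone can enolise only towards C2 (C11 is a cyclopropane ring-fusion carbon), and β-hydride elimination from C3 gives the C2=C3 enone and erases the helper stereocentre. No dienolate through C4 is ever formed.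

Step 11
Reactants: 18 2-[(1R,5S,6S,7S)-5-[(tert-butyldimethylsilyl)oxy]-4,6-dimethyl-2-oxobicyclo[4.1.0]hept-3-en-7-yl]-2-methylpropyl benzoate
Product: 19 2-[(1R,5S,6S,7S)-5-hydroxy-4,6-dimethyl-2-oxobicyclo[4.1.0]hept-3-en-7-yl]-2-methylpropyl benzoate
Conditions: HF·pyridine, THF, 0 °C to rt
Reagents that add atoms: none
Why: Fluoride desilylation under mildly acidic, base-free conditions, so the γ-proton on C4 is not removed and the benzoate is untouched; the hydroxyl ends up trans to the cyclopropane carbon C5 and cis to the C10 methyl.

Step 12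
Reactants: 19 2-[(1R,5S,6S,7S)-5-hydroxy-4,6-dimethyl-2-oxobicyclo[4.1.0]hept-3-en-7-yl]-2-methylpropyl benzoate
Product: 21 2-methyl-2-[(1R,5R,7S)-4-methyl-6-methylidene-2-oxobicyclo[3.1.1]hept-3-en-7-yl]propyl benzoate, via trifluoroacetate 20 (not isolated)
Conditions: (CF3CO)2O, pyridine, CH2Cl2, 0 °C; evaporate; (CF3)2CHOH, 2,6-di-tert-butylpyridine (1.5 equiv), 50 °C
Reagents that add atoms: trifluoroacetic anhydride, O=C(OC(=O)C(F)(F)F)C(F)(F)F (atoms of 20 only)
Why: The C4 hydroxyl is converted into a trifluoroacetate, which ionises in the strongly ionising, weakly nucleophilic fluoro alcohol and leaves from the face opposite to C5. As it leaves, the external cyclopropane bond C5–C10, nearly parallel to the developing empty orbital on C4, shifts to C4; the closest known reaction type is the solvolytic ring expansion of 1-methylcyclopropylcarbinyl esters to 1-methylcyclobutyl cations. The cyclobutane (C4, C5, C11, C10) is thus closed by a suprafacial 1,2-alkyl shift (ring expansion of the three-membered ring, not an exo or endo cyclisation), turning the bicyclo[4.1.0]heptenone into the bicyclo[3.1.1]heptenone while the charge moves from the enone-deactivated secondary C4 to the tertiary C10. The one new stereocentre, C4, is formed with inversion because C5 enters anti to the leaving group; C5 migrates with retention, so its exo chain ends on the face away from the enone bridge, the only arrangement from which the seven-membered ring can later close; C11 is untouched. The C10 cation loses a proton from its methyl group, since C4 and C11 are bridgeheads, and the hindered base takes up the acid so that the methylene is not re-protonated. Selectivity needed: external over ring-fusion bond, shift over homoallyl opening, elimination over capture. Secured by: the flat enone and the C1 carbonyl (C10–C11 is orthogonal to the empty orbital and its cleavage would place charge on C11), the C10 methyl (tertiary cation), the anti leaving group, and the benzoyloxymethyl group, whose carbonyl cannot reach C10. In bicyclo[3.1.1] locants the chain of 21 is on C7, which is C5 of the target.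

Step 13
Reactants: 21 2-methyl-2-[(1R,5R,7S)-4-methyl-6-methylidene-2-oxobicyclo[3.1.1]hept-3-en-7-yl]propyl benzoate
Product: 22 (1R,5R,7S)-7-(1-hydroxy-2-methylpropan-2-yl)-4-methyl-6-methylidenebicyclo[3.1.1]hept-3-en-2-one
Conditions: K2CO3 (0.3 equiv), MeOH, rt
Reagents that add atoms: none
Why: Base-catalysed transesterification removes the benzoate; the β,β-disubstituted enone does not add methoxide and has no proton whose removal would isomerise the skeleton.

Step 14
Reactants: 22 (1R,5R,7S)-7-(1-hydroxy-2-methylpropan-2-yl)-4-methyl-6-methylidenebicyclo[3.1.1]hept-3-en-2-one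
Product: 23 2-methyl-2-[(1R,5R,7S)-4-methyl-6-methylidene-2-oxobicyclo[3.1.1]hept-3-en-7-yl]propanal
Conditions: DMP, NaHCO3, CH2Cl2, rt
Reagents that add atoms: none
Why: Dess–Martin oxidation of a neopentyl primary alcohol to a non-enolisable aldehyde (C7).

Step 15
Reactants: 23 2-methyl-2-[(1R,5R,7S)-4-methyl-6-methylidene-2-oxobicyclo[3.1.1]hept-3-en-7-yl]propanal; 24 vinylmagnesium bromide
Product: 25 (1R,5R,7S)-7-(3-hydroxy-2-methylpent-4-en-2-yl)-4-methyl-6-methylidenebicyclo[3.1.1]hept-3-en-2-one (both carbinol epimers)
Conditions: CH2=CHMgBr (1.2 equiv), THF, −78 °C; aq. NH4Cl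
Reagents that add atoms: none
Why: Grignard 1,2-addition forms C7–C8; at −78 °C the aldehyde is far more electrophilic than the hindered, cross-conjugated C1 ketone. The new carbinol is oxidised in the next step, so its configuration does not matter.

Step 16
Reactants: 25 (1R,5R,7S)-7-(3-hydroxy-2-methylpent-4-en-2-yl)-4-methyl-6-methylidenebicyclo[3.1.1]hept-3-en-2-one
Product: 26 (1R,5R,7S)-4-methyl-6-methylidene-7-(2-methyl-3-oxopent-4-en-2-yl)bicyclo[3.1.1]hept-3-en-2-one
Conditions: DMP, NaHCO3, CH2Cl2, 0 °C; used at once
Reagents that add atoms: none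
Why: Dess–Martin oxidation of the allylic alcohol gives the vinyl ketone; C6 is quaternary, so the ketone cannot enolise on that side.

Step 17
Reactants: 26 (1R,5R,7S)-4-methyl-6-methylidene-7-(2-methyl-3-oxopent-4-en-2-yl)bicyclo[3.1.1]hept-3-en-2-one
Product: 27 (4R,5S,10R,11R)-longipin-2-ene-1,7-dione (target numbering; tricyclic diketone with C8 and C9 as CH2)
Conditions: Fe(acac)3 (30 mol%), PhSiH3 (2.5 equiv, slow addition), EtOH/(CH2OH)2 (5:1), 0.005 M, 60 °C
Reagents that add atoms: none
Why: Hydrogen-atom-transfer radical conjugate addition (reductive olefin coupling): the iron hydride delivers H to the CH2 of the electron-rich 1,1-disubstituted alkene, creating the C10 methyl and a tertiary C10 radical, which adds to the unsubstituted terminus C9 of the vinyl ketone (7-endo Giese closure). The chain on C5 is cis-1,3 to the radical across the cyclobutane, so C9 can bond only on the face away from the enone bridge, which fixes C10.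

Step 18
Reactants: 27 (4R,5S,10R,11R)-longipin-2-ene-1,7-dione
Product: 28 (4R,5S,10R,11R)-longipina-2,8-diene-1,7-dione
Conditions: IBX (2.5 equiv), DMSO/fluorobenzene (1:2), 70 °C
Reagents that add atoms: none
Why: IBX dehydrogenation of a ketone through its enol; the C7 ketone can enolise only towards C8, the C1 ketone has no enolisable α-hydrogen, and the quaternary C10 prevents over-oxidation.

Step 19
Reactants: 28 (4R,5S,10R,11R)-longipina-2,8-diene-1,7-dione
Product: 30 (4R,5S,9R,10R,11R)-9-hydroxylongipin-2-ene-1,7-dione, via C9 pinacolboronate 29 (not isolated)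
Conditions: CuCl (5 mol%), (R,S)-Josiphos [(R)-1-[(S)-2-(diphenylphosphino)ferrocenyl]ethyldicyclohexylphosphine] (5.5 mol%), NaOtBu (8 mol%), B2pin2 (1.1 equiv), MeOH (2 equiv), THF, rt; NaBO3·4H2O, THF/H2O, rt
Reagents that add atoms: bis(pinacolato)diboron, CC1(C)OB(OC1(C)C)B1OC(C)(C)C(C)(C)O1 (boron of 29 only); sodium perborate, [Na+].[O-]OB=O (hydroxyl oxygen of 30)
Why: Copper-catalysed asymmetric conjugate borylation, then C–B oxidation with retention. The β-monosubstituted C8=C9 enone reacts before the β,β-disubstituted, bridgehead-flanked C2=C3 enone. Because the two faces of C9 differ only through the remote enone, the chiral phosphine decides the face and sets C9 (O9 cis to the C10 methyl).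

Step 20
Reactants: 30 (4R,5S,9R,10R,11R)-9-hydroxylongipin-2-ene-1,7-dione; 31 (E)-2-methylbut-2-enal
Product: 32 (4R,5S,7R,9R,10R,11R)-7-hydroxy-1-oxolongipin-2-en-9-yl (2E)-2-methylbut-2-enoate
Conditions: SmI2 (30 mol%), 31 (6 equiv), THF, −10 °C
Reagents that add atoms: none
Why: Evans–Tishchenko reduction: the samarium alkoxide (trivalent samarium formed in situ) holds the hemiacetal of the C9 hydroxyl and the aldehyde, and hydride passes through a six-membered chair to the C7 ketone on the face of the C9 oxygen. This gives the 7,9-trans (1,3-anti) relationship, turns the hemiacetal carbon into the tiglate on O9 and leaves only O7 free; the untethered C1 enone is not reduced.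

Step 21
Reactants: 32 (4R,5S,7R,9R,10R,11R)-7-hydroxy-1-oxolongipin-2-en-9-yl (2E)-2-methylbut-2-enoate; 33 3-methylbutanoyl chloride
Product: 34 (4R,5S,7R,9R,10R,11R)-7-(3-methylbutanoyloxy)-1-oxolongipin-2-en-9-yl (2E)-2-methylbut-2-enoate (CNP0194415.1)
Conditions: pyridine, DMAP (0.2 equiv), CH2Cl2, 0 to 40 °C
Reagents that add atoms: none
Why: DMAP-catalysed acylation of the remaining hindered secondary alcohol; no stereocentre is touched.

## Compound list

1 | 2,2-dimethylpropane-1,3-diol | OCC(C)(C)CO | starting material
2 | 3-hydroxy-2,2-dimethylpropyl benzoate | OCC(C)(C)COC(=O)c1ccccc1 | intermediate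
3 | 2,2-dimethyl-3-oxopropyl benzoate | O=CC(C)(C)COC(=O)c1ccccc1 | intermediate
4 | 2-(triphenylphosphoranylidene)propanal | CC(C=O)=P(c1ccccc1)(c1ccccc1)c1ccccc1 | starting material
5 | (3E)-2,2,4-trimethyl-5-oxopent-3-en-1-yl benzoate | O=C/C(C)=C/C(C)(C)COC(=O)c1ccccc1 | intermediate
6 | (Z)-crotylboronic acid pinacol ester | C/C=C\CB1OC(C)(C)C(C)(C)O1 | starting material
7 | pinacol borate ester of 8 (O–B bond at C5 of the octadienyl chain) | C=C[C@@H](C)[C@H](OB1OC(C)(C)C(C)(C)O1)/C(C)=C/C(C)(C)COC(=O)c1ccccc1 | intermediate (not isolated)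
8 | (3E,5S,6R)-5-hydroxy-2,2,4,6-tetramethylocta-3,7-dien-1-yl benzoate (5,6-syn) | C=C[C@@H](C)[C@H](O)/C(C)=C/C(C)(C)COC(=O)c1ccccc1 | intermediate
9 | (3E,5S,6R)-5-[(tert-butyldimethylsilyl)oxy]-2,2,4,6-tetramethylocta-3,7-dien-1-yl benzoate | C=C[C@@H](C)[C@H](O[Si](C)(C)C(C)(C)C)/C(C)=C/C(C)(C)COC(=O)c1ccccc1 | intermediate
10 | B-alkyl-9-borabicyclo[3.3.1]nonane from 9 (boron on the terminal carbon) | C1CCC2CCCC1B2CC[C@@H](C)[C@H](O[Si](C)(C)C(C)(C)C)/C(C)=C/C(C)(C)COC(=O)c1ccccc1 | intermediate (not isolated)
11 | (3E,5S,6R)-5-[(tert-butyldimethylsilyl)oxy]-8-hydroxy-2,2,4,6-tetramethyloct-3-en-1-yl benzoate | OCC[C@@H](C)[C@H](O[Si](C)(C)C(C)(C)C)/C(C)=C/C(C)(C)COC(=O)c1ccccc1 | intermediate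
12 | (3R,4S,5E)-8-(benzoyloxy)-4-[(tert-butyldimethylsilyl)oxy]-3,5,7,7-tetramethyloct-5-enoic acid | OC(=O)C[C@@H](C)[C@H](O[Si](C)(C)C(C)(C)C)/C(C)=C/C(C)(C)COC(=O)c1ccccc1 | intermediate
13 | (trimethylsilyl)diazomethane | C[Si](C)(C)C=[N+]=[N-] | starting material
14 | mixed ethyl carbonic anhydride of 12 | CCOC(=O)OC(=O)C[C@@H](C)[C@H](O[Si](C)(C)C(C)(C)C)/C(C)=C/C(C)(C)COC(=O)c1ccccc1 | intermediate (not isolated)
15 | (3E,5S,6R)-5-[(tert-butyldimethylsilyl)oxy]-9-diazo-2,2,4,6-tetramethyl-8-oxonon-3-en-1-yl benzoate | [N-]=[N+]=CC(=O)C[C@@H](C)[C@H](O[Si](C)(C)C(C)(C)C)/C(C)=C/C(C)(C)COC(=O)c1ccccc1 | intermediate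
16 | 2-[(1R,4R,5S,6S,7S)-5-[(tert-butyldimethylsilyl)oxy]-4,6-dimethyl-2-oxobicyclo[4.1.0]heptan-7-yl]-2-methylpropyl benzoate (chain exo; silyloxy trans to the cyclopropane CH and to the 4-methyl) | O=C(OCC(C)(C)[C@@H]1[C@H]2C(=O)C[C@@H](C)[C@H](O[Si](C)(C)C(C)(C)C)[C@@]12C)c1ccccc1 | intermediate
17 | 2-trimethylsilyl enol ether of 16 (C2=C3 of the bicycle) | O=C(OCC(C)(C)[C@@H]1[C@H]2C(O[Si](C)(C)C)=C[C@@H](C)[C@H](O[Si](C)(C)C(C)(C)C)[C@@]12C)c1ccccc1 | intermediate (not isolated)
18 | 2-[(1R,5S,6S,7S)-5-[(tert-butyldimethylsilyl)oxy]-4,6-dimethyl-2-oxobicyclo[4.1.0]hept-3-en-7-yl]-2-methylpropyl benzoate | O=C(OCC(C)(C)[C@@H]1[C@H]2C(=O)C=C(C)[C@H](O[Si](C)(C)C(C)(C)C)[C@@]12C)c1ccccc1 | intermediate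
19 | 2-[(1R,5S,6S,7S)-5-hydroxy-4,6-dimethyl-2-oxobicyclo[4.1.0]hept-3-en-7-yl]-2-methylpropyl benzoate (hydroxyl anti to the cyclopropane carbon bearing the exo chain) | O=C(OCC(C)(C)[C@@H]1[C@H]2C(=O)C=C(C)[C@H](O)[C@@]12C)c1ccccc1 | intermediate (key-step precursor)
20 | 5-O-trifluoroacetate of 19 | O=C(OCC(C)(C)[C@@H]1[C@H]2C(=O)C=C(C)[C@H](OC(=O)C(F)(F)F)[C@@]12C)c1ccccc1 | intermediate (not isolated)
21 | 2-methyl-2-[(1R,5R,7S)-4-methyl-6-methylidene-2-oxobicyclo[3.1.1]hept-3-en-7-yl]propyl benzoate (chain anti to the enone bridge) | O=C(OCC(C)(C)[C@@H]1[C@H]2C(=O)C=C(C)[C@@H]1C2=C)c1ccccc1 | intermediate (key-step product)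
22 | (1R,5R,7S)-7-(1-hydroxy-2-methylpropan-2-yl)-4-methyl-6-methylidenebicyclo[3.1.1]hept-3-en-2-one | OCC(C)(C)[C@@H]1[C@H]2C(=O)C=C(C)[C@@H]1C2=C | intermediate
23 | 2-methyl-2-[(1R,5R,7S)-4-methyl-6-methylidene-2-oxobicyclo[3.1.1]hept-3-en-7-yl]propanal | O=CC(C)(C)[C@@H]1[C@H]2C(=O)C=C(C)[C@@H]1C2=C | intermediate
24 | vinylmagnesium bromide | C=C[Mg]Br | starting material
25 | (1R,5R,7S)-7-(3-hydroxy-2-methylpent-4-en-2-yl)-4-methyl-6-methylidenebicyclo[3.1.1]hept-3-en-2-one (carbinol epimers) | C=CC(O)C(C)(C)[C@@H]1[C@H]2C(=O)C=C(C)[C@@H]1C2=C | intermediate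
26 | (1R,5R,7S)-4-methyl-6-methylidene-7-(2-methyl-3-oxopent-4-en-2-yl)bicyclo[3.1.1]hept-3-en-2-one | C=CC(=O)C(C)(C)[C@@H]1[C@H]2C(=O)C=C(C)[C@@H]1C2=C | intermediate
27 | (4R,5S,10R,11R)-longipin-2-ene-1,7-dione (target numbering) | C1CC(=O)C(C)(C)[C@@H]2[C@H]3C(=O)C=C(C)[C@@H]2[C@]31C | intermediate
28 | (4R,5S,10R,11R)-longipina-2,8-diene-1,7-dione | C1=CC(=O)C(C)(C)[C@@H]2[C@H]3C(=O)C=C(C)[C@@H]2[C@]31C | intermediate
29 | 9-(4,4,5,5-tetramethyl-1,3,2-dioxaborolan-2-yl)longipin-2-ene-1,7-dione (boron on the C9 face later occupied by oxygen) | CC1(C)OB(OC1(C)C)[C@@H]1CC(=O)C(C)(C)[C@@H]2[C@H]3C(=O)C=C(C)[C@@H]2[C@]31C | intermediate (not isolated)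
30 | (4R,5S,9R,10R,11R)-9-hydroxylongipin-2-ene-1,7-dione (hydroxyl cis to the C10 methyl) | O[C@@H]1CC(=O)C(C)(C)[C@@H]2[C@H]3C(=O)C=C(C)[C@@H]2[C@]31C | intermediate
31 | (E)-2-methylbut-2-enal | C/C=C(\C)C=O | starting material
32 | (4R,5S,7R,9R,10R,11R)-7-hydroxy-1-oxolongipin-2-en-9-yl (2E)-2-methylbut-2-enoate (7,9-trans) | C/C=C(\C)C(=O)O[C@@H]1C[C@@H](O)C(C)(C)[C@@H]2[C@H]3C(=O)C=C(C)[C@@H]2[C@]31C | intermediate
33 | 3-methylbutanoyl chloride | CC(C)CC(=O)Cl | starting material
34 | (4R,5S,7R,9R,10R,11R)-7-(3-methylbutanoyloxy)-1-oxolongipin-2-en-9-yl (2E)-2-methylbut-2-enoate, CNP0194415.1 | C/C=C(\C)C(=O)O[C@@H]1C[C@@H](OC(=O)CC(C)C)C(C)(C)[C@@H]2[C@H]3C(=O)C=C(C)[C@@H]2[C@]31C | target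

## Step count and least certain steps

Total: 21 steps. Longest linear sequence: 21 steps (1 to 34).

**Step 12 (key step).** Three things may go wrong: ionisation may be slow because the enone withdraws electron density from C4; the C10 cation may be captured by trifluoroacetate or solvent, or the methylene re-protonated and drained into addition products, instead of clean loss of the methyl proton; and the cation may open to the homoallyl cation at C5. Fallback, setting out from 19 and returning at 21: capture the cation deliberately. Dilute HClO4 in aqueous acetone should convert 19 into the tertiary cyclobutanol 2-[(1R,5R,7S)-6-hydroxy-4,6-dimethyl-2-oxobicyclo[3.1.1]hept-3-en-7-yl]-2-methylpropyl benzoate F1 (the classical cyclopropylcarbinol-to-cyclobutanol rearrangement, either C10 epimer). Syn elimination with the Burgess reagent in benzene at 50 °C, for which only the methyl hydrogens are available, then gives 21.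

**Step 17.** The 7-endo closure may be slower than reduction of the C10 radical or of the vinyl ketone by the iron hydride and silane, or than intermolecular addition. Fallback, setting out from 25 and returning at 27: separate radical generation from the hydride chemistry. Markovnikov hydrochlorination of the methylidene group (Co(BF4)2·6H2O with a salen-type ligand, t-BuOOH, PhSiH3, TsCl, EtOH) should give the tertiary chloride (1S,5R,7S)-6-chloro-7-(3-hydroxy-2-methylpent-4-en-2-yl)-4,6-dimethylbicyclo[3.1.1]hept-3-en-2-one F2. Dess–Martin oxidation then gives the chloro vinyl ketone (1S,5R,7S)-6-chloro-4,6-dimethyl-7-(2-methyl-3-oxopent-4-en-2-yl)bicyclo[3.1.1]hept-3-en-2-one F3. Slow addition of Bu3SnH and AIBN in benzene at 80 °C generates the same C10 radical by chlorine abstraction at a low, controllable hydride concentration and closes to 27.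

**Step 19.** Boron may also add to the C2=C3 enone, or the ligand may not discriminate the faces of the hindered, neopentyl C9; base-induced loss of water or retro-aldol opening of 30 may occur during the oxidation. Fallback, setting out from 28 and returning at 30: put the oxygen on C9 by catalyst-controlled nucleophilic epoxidation. Aqueous H2O2 with a 9-amino-9-deoxy-epi-quinine trifluoroacetate salt should give the epoxy ketone 8,9-epoxylongipin-2-ene-1,7-dione F4 (oxygen on the face of the C10 methyl). SmI2 in THF/MeOH at −78 °C then cleaves the Cα–O bond to give 30.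

**Step 20.** Hemiacetal formation and hydride transfer from a conjugated, α-branched aldehyde may be slow, so that samarium-promoted retro-aldol opening of 30 or 1,3-acyl migration competes. Fallback, setting out from 30 and returning at 34: stepwise, reagent-controlled reduction.
- TBSOTf and 2,6-lutidine give the silyl ether 9-[(tert-butyldimethylsilyl)oxy]longipin-2-ene-1,7-dione F5.
- (S)-Me-CBS with BH3·SMe2 reduces the C7 ketone (large group: quaternary C6; small group: C8H2) and also C1, giving the diol 9-[(tert-butyldimethylsilyl)oxy]longipin-2-ene-1,7-diol F6.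
- MnO2 in CH2Cl2 re-oxidises only the allylic C1 carbinol, giving 9-[(tert-butyldimethylsilyl)oxy]-7-hydroxylongipin-2-en-1-one F7.
- Acylation with 33, pyridine and DMAP gives 9-[(tert-butyldimethylsilyl)oxy]-1-oxolongipin-2-en-7-yl 3-methylbutanoate F8.
- HF·pyridine gives 9-hydroxy-1-oxolongipin-2-en-7-yl 3-methylbutanoate F9.
- Yamaguchi esterification with tiglic acid (2,4,6-trichlorobenzoyl chloride, Et3N, DMAP, toluene) gives 34.

## Further compounds

F1 | step 12 | 2-[(1R,5R,7S)-6-hydroxy-4,6-dimethyl-2-oxobicyclo[3.1.1]hept-3-en-7-yl]-2-methylpropyl benzoate (C6 epimers) | O=C(OCC(C)(C)[C@@H]1[C@H]2C(=O)C=C(C)[C@@H]1C2(C)O)c1ccccc1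
F2 | step 17 | 6-chloro-7-(3-hydroxy-2-methylpent-4-en-2-yl)-4,6-dimethylbicyclo[3.1.1]hept-3-en-2-one, ring configuration as in 25 (C6 and carbinol epimers) | C=CC(O)C(C)(C)[C@@H]1[C@H]2C(=O)C=C(C)[C@@H]1C2(C)Cl
F3 | step 17 | 6-chloro-4,6-dimethyl-7-(2-methyl-3-oxopent-4-en-2-yl)bicyclo[3.1.1]hept-3-en-2-one, ring configuration as in 26 (C6 epimers) | C=CC(=O)C(C)(C)[C@@H]1[C@H]2C(=O)C=C(C)[C@@H]1C2(C)Cl
F4 | step 19 | 8,9-epoxylongipin-2-ene-1,7-dione (epoxide oxygen cis to the C10 methyl) | [C@@H]12O[C@@H]1C(=O)C(C)(C)[C@@H]3[C@H]4C(=O)C=C(C)[C@@H]3[C@]42C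
F5 | step 20 | 9-[(tert-butyldimethylsilyl)oxy]longipin-2-ene-1,7-dione | CC(C)(C)[Si](C)(C)O[C@@H]1CC(=O)C(C)(C)[C@@H]2[C@H]3C(=O)C=C(C)[C@@H]2[C@]31C
F6 | step 20 | 9-[(tert-butyldimethylsilyl)oxy]longipin-2-ene-1,7-diol (7R; C1 epimers) | CC(C)(C)[Si](C)(C)O[C@@H]1C[C@@H](O)C(C)(C)[C@@H]2[C@H]3C(O)C=C(C)[C@@H]2[C@]31C
F7 | step 20 | 9-[(tert-butyldimethylsilyl)oxy]-7-hydroxylongipin-2-en-1-one (7,9-trans) | CC(C)(C)[Si](C)(C)O[C@@H]1C[C@@H](O)C(C)(C)[C@@H]2[C@H]3C(=O)C=C(C)[C@@H]2[C@]31C
F8 | step 20 | 9-[(tert-butyldimethylsilyl)oxy]-1-oxolongipin-2-en-7-yl 3-methylbutanoate | CC(C)(C)[Si](C)(C)O[C@@H]1C[C@@H](OC(=O)CC(C)C)C(C)(C)[C@@H]2[C@H]3C(=O)C=C(C)[C@@H]2[C@]31C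
F9 | step 20 | 9-hydroxy-1-oxolongipin-2-en-7-yl 3-methylbutanoate | O[C@@H]1C[C@@H](OC(=O)CC(C)C)C(C)(C)[C@@H]2[C@H]3C(=O)C=C(C)[C@@H]2[C@]31C
A1 | alternative 1 | (4+3) cycloadduct: bicyclo[5.4.0]undecenone with C7 ketone, C9 silyl ether and dioxolane at C1 | CC(C)(C)[Si](C)(C)O[C@@H]1CC(=O)C(C)(C)[C@@H]2C(CCC3(OCCO3)C2)=C1C
A2 | alternative 1 | 1-silyloxy-2-methyl diene on the ketal-protected cyclohexene (enol ether geometry left open) | CC(C)(C)[Si](C)(C)OC=C(C)C1=CCC2(CC1)OCCO2
A3 | alternative 1 | 3-bromo-3-methylbutan-2-one | CC(=O)C(C)(C)Br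
A4 | alternative 2 | 9-hydroxylongipin-2-en-7-yl 3-methylbutanoate | O[C@@H]1C[C@@H](OC(=O)CC(C)C)C(C)(C)[C@@H]2[C@H]3CC=C(C)[C@@H]2[C@]31C
A5 | alternative 2 | cis-fused 9,10-epoxyhimachal-3-en-7-yl 3-methylbutanoate (target numbering) | O1[C@@H]2C[C@@H](OC(=O)CC(C)C)C(C)(C)[C@H]3C=C(C)CC[C@H]3[C@]12C
A6 | alternative 3 | 9-methoxylongipina-2,8-diene-1,7-dione (vinylogous ester enone) | COC1=CC(=O)C(C)(C)[C@@H]2[C@H]3C(=O)C=C(C)[C@@H]2[C@]31C
A7 | alternative 3 | meso 4,11-diacetyl bicyclo[4.1.1]octenone vinylogous ester (target numbering) | COC1=CC(=O)C(C)(C)[C@@H]2[C@@H](C(C)=O)[C@@]1(C)[C@H]2C(C)=O
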